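**Retrosynthetic overview**
1. Target 26 ⇐ C2 desilylation ⇐ chloride opening at C13 of the 11α,13-epoxide 24 ⇐ nucleophilic epoxidation of α-methylene lactone 23 ⇐ Mitsunobu inversion/acetylation at C8 of 22.
2. Key step: 22 ⇐ intramolecular CrCl2 Barbier allylation of the bromomethylbutenolide aldehyde 20. One step closes the ten-membered ring (C7–C8), sets C7 and C8 and unveils the exo-methylene lactone, in place of the usual intermolecular allylation plus separate macrocyclisation.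
3. 20 ⇐ butenolide 17 (trans-hydroalumination/iodination, then Pd carbonylation) ⇐ propargylic alcohol 14 (C6 set by Midland reduction of ynone 13).
4. 13 ⇐ enoate 9 + propargyl ether 10; 9 ⇐ asymmetric vinylogous Mukaiyama aldol (sets C2 and E-C4=C5) of Z-enal 4 with dienolate 7; 4 ⇐ anhydromevalonolactone 1, whose ring locks Z-C1=C10.
5. Ring order: butenolide first (step 10), cyclodecadiene last (step 14).

Assumption: atom labels C1–C13 follow germacranolide numbering (lactone C6–O/C12, acetate on C8, free hydroxyl on C2, chlorohydrin C11/C13), and 1, 5 and 10 are taken as purchasable.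

**Route**

Step 1
Reactants: 1 4-methyl-5,6-dihydro-2H-pyran-2-one
Product: 2 (2Z)-5-hydroxy-N-methoxy-N,3-dimethylpent-2-enamide
Conditions: MeNH(OMe)·HCl, i-PrMgCl, THF, −20 → 0 °C; aq. NH4Cl; crude used at once
Reagents that add atoms: N,O-dimethylhydroxylamine hydrochloride, CNOC.Cl
Why: Weinreb aminolysis of the lactone by ClMgN(OMe)Me (acyl–oxygen cleavage) opens the ring without touching the alkene, so the ring-enforced cis geometry becomes the Z-C1=C10 alkene.

Step 2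
Reactants: 2 (2Z)-5-hydroxy-N-methoxy-N,3-dimethylpent-2-enamide
Product: 3 (2Z)-5-[(tert-butyldimethylsilyl)oxy]-N-methoxy-N,3-dimethylpent-2-enamide
Conditions: TBSCl, imidazole, DMF, 0 → 25 °C
Reagents that add atoms: tert-butyldimethylsilyl chloride, CC(C)(C)[Si](C)(C)Cl
Why: Imidazole-mediated silylation of the primary alcohol blocks relactonisation and masks the C8 hydroxyl.

Step 3
Reactants: 3 (2Z)-5-[(tert-butyldimethylsilyl)oxy]-N-methoxy-N,3-dimethylpent-2-enamide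
Product: 4 (2Z)-5-[(tert-butyldimethylsilyl)oxy]-3-methylpent-2-enal
Conditions: i-Bu2AlH, THF, −78 °C; Rochelle salt work-up; used cold
Reagents that add atoms: none
Why: Weinreb amide reduction stops at the chelated tetrahedral intermediate, so the Z-enal is released only on work-up, without over-reduction or Z/E isomerisation.

Step 4
Reactants: 5 methyl 3-methylbut-2-enoate
Product: 7 tert-butyl{[(1Z)-1-methoxy-3-methylbuta-1,3-dien-1-yl]oxy}dimethylsilane, via lithium dienolate 6 (not isolated)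
Conditions: LiN(i-Pr)2, THF, −78 °C; then TBSCl, DMPU, −78 → 0 °C
Reagents that add atoms: tert-butyldimethylsilyl chloride, CC(C)(C)[Si](C)(C)Cl
Why: Kinetic γ-deprotonation of the senecioate ester followed by O-silylation gives the silyl dienolate (silyl ketene acetal formation); its ketene-acetal geometry does not matter in step 5.

Step 5
Reactants: 4 (2Z)-5-[(tert-butyldimethylsilyl)oxy]-3-methylpent-2-enal; 7 tert-butyl{[(1Z)-1-methoxy-3-methylbuta-1,3-dien-1-yl]oxy}dimethylsilane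
Product: 8 methyl (2E,5S,6Z)-9-[(tert-butyldimethylsilyl)oxy]-5-hydroxy-3,7-dimethylnona-2,6-dienoate
Conditions: SiCl4 (1.1 equiv), (S,S)-binaphthyldiamine-derived bisphosphoramide (Denmark catalyst, 5 mol %), i-Pr2NEt (0.2 equiv), CH2Cl2, −78 °C; sat. aq. NaHCO3
Reagents that add atoms: none
Why: Lewis-base-catalysed, SiCl4-mediated vinylogous Mukaiyama aldol: exclusive γ-attack gives the E-enoate, and the chiral phosphoramide-bound silyl cation directs the dienolate to the Si face of the aldehyde, setting C2 as S (the facial sense of the chosen antipode is confirmed by Mosher ester analysis, the other antipode being equally available).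

Step 6
Reactants: 8 methyl (2E,5S,6Z)-9-[(tert-butyldimethylsilyl)oxy]-5-hydroxy-3,7-dimethylnona-2,6-dienoate
Product: 9 methyl (2E,5S,6Z)-5,9-bis[(tert-butyldimethylsilyl)oxy]-3,7-dimethylnona-2,6-dienoate
Conditions: TBSCl, imidazole, DMF, 25 °C
Reagents that add atoms: tert-butyldimethylsilyl chloride, CC(C)(C)[Si](C)(C)Cl
Why: Silylation of the secondary allylic alcohol; this ether is carried to the last step.

Step 7
Reactants: 9 methyl (2E,5S,6Z)-5,9-bis[(tert-butyldimethylsilyl)oxy]-3,7-dimethylnona-2,6-dienoate; 10 tert-butyldimethyl(prop-2-yn-1-yloxy)silane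
Product: 13 (5E,8S,9Z)-1,8,12-tris[(tert-butyldimethylsilyl)oxy]-6,10-dimethyldodeca-5,9-dien-2-yn-4-one, via Weinreb amide 11 (not isolated), via alkynylmagnesium chloride 12 (not isolated)
Conditions: MeNH(OMe)·HCl, i-PrMgCl, THF, −20 → 0 °C (9 → 11); then 12 (from 10, i-PrMgCl, THF, 0 → 25 °C), 0 → 25 °C; aq. NH4Cl
Reagents that add atoms: none
Why: One-pot Weinreb amide formation and ketone synthesis: the alkynyl Grignard adds once and the magnesium chelate holds the tetrahedral intermediate until work-up, so neither over-addition nor 1,4-addition occurs.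

Step 8
Reactants: 13 (5E,8S,9Z)-1,8,12-tris[(tert-butyldimethylsilyl)oxy]-6,10-dimethyldodeca-5,9-dien-2-yn-4-one
Product: 14 (4R,5E,8S,9Z)-1,8,12-tris[(tert-butyldimethylsilyl)oxy]-6,10-dimethyldodeca-5,9-dien-2-yn-4-ol
Conditions: (R)-Alpine-Borane [B-(isopinocampheyl)-9-borabicyclo[3.3.1]nonane from (+)-α-pinene], THF (concentrated), 25 °C, 48 h; then HOCH2CH2NH2, Et2O
Reagents that add atoms: none
Why: Midland reduction: β-hydride transfer from the pinanyl group through a boat-like six-membered transition state, with the rod-like alkynyl group in the small-substituent position, gives the (R)-carbinol at C6, as for simple 1-alkyn-3-ones.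

Step 9
Reactants: 14 (4R,5E,8S,9Z)-1,8,12-tris[(tert-butyldimethylsilyl)oxy]-6,10-dimethyldodeca-5,9-dien-2-yn-4-ol
Product: 16 (2Z,4R,5E,8S,9Z)-1,8,12-tris[(tert-butyldimethylsilyl)oxy]-2-iodo-6,10-dimethyldodeca-2,5,9-trien-4-ol, via vinylalanate 15 (not isolated)
Conditions: NaAlH2(OCH2CH2OCH3)2 (Red-Al), THF, 0 °C; EtOAc; then iodine, THF, −78 → 0 °C
Reagents that add atoms: iodine, [I][I]
Why: Alkoxide-directed trans-hydroalumination puts aluminium on C11 in a five-membered oxa-aluminacycle, and iodinolysis with retention gives the Z-iodoalkene with iodine cis to C6.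

Step 10
Reactants: 16 (2Z,4R,5E,8S,9Z)-1,8,12-tris[(tert-butyldimethylsilyl)oxy]-2-iodo-6,10-dimethyldodeca-2,5,9-trien-4-ol
Product: 17 (5R)-5-{(1E,4S,5Z)-4,8-bis[(tert-butyldimethylsilyl)oxy]-2,6-dimethylocta-1,5-dien-1-yl}-3-{[(tert-butyldimethylsilyl)oxy]methyl}furan-2(5H)-one
Conditions: PdCl2(PPh3)2 (5 mol %), CO (1 atm), i-Pr2NEt, THF, 25 °C
Reagents that add atoms: carbon monoxide, [C-]#[O+]
Why: Carbonylative lactonisation: oxidative addition of the C–I bond to zerovalent palladium, CO insertion and capture of the acylpalladium by the cis C6 hydroxyl close the butenolide without breaking the C6–O bond (hindered amine and room temperature protect the γ-stereocentre).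

Step 11
Reactants: 17 (5R)-5-{(1E,4S,5Z)-4,8-bis[(tert-butyldimethylsilyl)oxy]-2,6-dimethylocta-1,5-dien-1-yl}-3-{[(tert-butyldimethylsilyl)oxy]methyl}furan-2(5H)-one
Product: 18 (5R)-5-{(1E,4S,5Z)-4-[(tert-butyldimethylsilyl)oxy]-8-hydroxy-2,6-dimethylocta-1,5-dien-1-yl}-3-(hydroxymethyl)furan-2(5H)-one
Conditions: HF·pyridine, pyridine, THF, 0 °C
Reagents that add atoms: none
Why: Buffered HF·pyridine cleaves the two unhindered primary TBS ethers far faster than the secondary allylic one (steric selectivity of silyl ether cleavage).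

Step 12
Reactants: 18 (5R)-5-{(1E,4S,5Z)-4-[(tert-butyldimethylsilyl)oxy]-8-hydroxy-2,6-dimethylocta-1,5-dien-1-yl}-3-(hydroxymethyl)furan-2(5H)-one
Product: 19 (5R)-3-(bromomethyl)-5-{(1E,4S,5Z)-4-[(tert-butyldimethylsilyl)oxy]-8-hydroxy-2,6-dimethylocta-1,5-dien-1-yl}furan-2(5H)-one
Conditions: NBS, Me2S, CH2Cl2, −20 → 0 °C
Reagents that add atoms: N-bromosuccinimide, O=C1CCC(=O)N1Br
Why: Corey–Kim bromination: only the allylic alkoxysulfonium on the butenolide is displaced by bromide (SN2), while the saturated primary C8 alcohol is returned unchanged.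

Step 13
Reactants: 19 (5R)-3-(bromomethyl)-5-{(1E,4S,5Z)-4-[(tert-butyldimethylsilyl)oxy]-8-hydroxy-2,6-dimethylocta-1,5-dien-1-yl}furan-2(5H)-one
Product: 20 (3Z,5S,7E)-8-[(2R)-4-(bromomethyl)-5-oxo-2,5-dihydrofuran-2-yl]-5-[(tert-butyldimethylsilyl)oxy]-3,7-dimethylocta-3,7-dienal
Conditions: Dess–Martin periodinane, NaHCO3, CH2Cl2, 0 °C; filtered and used at once
Reagents that add atoms: none
Why: Dess–Martin oxidation under buffered neutral conditions gives the β,γ-unsaturated aldehyde without migration of the C1=C10 alkene into conjugation.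

Step 14
Reactants: 20 (3Z,5S,7E)-8-[(2R)-4-(bromomethyl)-5-oxo-2,5-dihydrofuran-2-yl]-5-[(tert-butyldimethylsilyl)oxy]-3,7-dimethylocta-3,7-dienal
Product: 22 (3aR,4S,6Z,8S,10E,11aR)-8-[(tert-butyldimethylsilyl)oxy]-4-hydroxy-6,10-dimethyl-3-methylidene-3a,4,5,8,9,11a-hexahydrocyclodeca[b]furan-2(3H)-one, via allylchromium dichloride 21 (not isolated)
Conditions: CrCl2 (8 equiv), THF, 25 °C, syringe-pump addition of 20 over 12 h (final 2 mM); aq. NH4Cl
Reagents that add atoms: none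
Why: Proposed new method: CrCl2 reduces the allylic bromide to the allylchromium dichloride 21 (trivalent chromium), which adds through C7 (SE2′) to the tethered aldehyde in a chair Zimmerman–Traxler transition state. The bond forms on the butenolide face opposite the C5 side chain (7R, trans-lactone), and with the ring-fixed E-type allyl unit and C9 equatorial the 7,8-anti alcohol (8S) results. The closest known chemistry is the intermolecular Cr- or Zn-mediated Barbier allylation of aldehydes (β,γ-unsaturated ones included) with 3-(bromomethyl)furan-2(5H)-ones, which is anti-selective, together with CrCl2 (Nozaki–Hiyama) macrocyclisations of ω-formyl allylic bromides.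

Step 15
Reactants: 22 (3aR,4S,6Z,8S,10E,11aR)-8-[(tert-butyldimethylsilyl)oxy]-4-hydroxy-6,10-dimethyl-3-methylidene-3a,4,5,8,9,11a-hexahydrocyclodeca[b]furan-2(3H)-one
Product: 23 (3aR,4R,6Z,8S,10E,11aR)-8-[(tert-butyldimethylsilyl)oxy]-6,10-dimethyl-3-methylidene-2-oxo-2,3,3a,4,5,8,9,11a-octahydrocyclodeca[b]furan-4-yl acetate
Conditions: PPh3 and DIAD (premixed), AcOH, toluene, 0 → 25 °C
Reagents that add atoms: acetic acid, CC(=O)O
Why: Mitsunobu reaction: acetate displaces the C8 alkoxyphosphonium by SN2 with inversion, so the acetate is installed and C8 is corrected from S to R in one operation (the betaine is pre-formed so that free PPh3 does not add to the methylene lactone).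

Step 16
Reactants: 23 (3aR,4R,6Z,8S,10E,11aR)-8-[(tert-butyldimethylsilyl)oxy]-6,10-dimethyl-3-methylidene-2-oxo-2,3,3a,4,5,8,9,11a-octahydrocyclodeca[b]furan-4-yl acetate
Product: 24 (3R,3aR,4R,6Z,8S,10E,11aR)-8-[(tert-butyldimethylsilyl)oxy]-6,10-dimethyl-2-oxo-3a,4,5,8,9,11a-hexahydro-2H-spiro[cyclodeca[b]furan-3,2'-oxiran]-4-yl acetate (11α,13-epoxide)
Conditions: t-BuOOH (anhydrous, in decane), DBU, CH2Cl2, 0 °C
Reagents that add atoms: tert-butyl hydroperoxide, CC(C)(C)OO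
Why: Weitz–Scheffer nucleophilic epoxidation: t-BuOO− adds only to the electron-poor exocyclic alkene (both trisubstituted alkenes are inert), and the enolate closes on oxygen from the α face of C11, anti to the C7–C8 bond, giving the 11α,13-epoxide.

Step 17
Reactants: 24 (3R,3aR,4R,6Z,8S,10E,11aR)-8-[(tert-butyldimethylsilyl)oxy]-6,10-dimethyl-2-oxo-3a,4,5,8,9,11a-hexahydro-2H-spiro[cyclodeca[b]furan-3,2'-oxiran]-4-yl acetate
Product: 25 (3S,3aR,4R,6Z,8S,10E,11aR)-8-[(tert-butyldimethylsilyl)oxy]-3-(chloromethyl)-3-hydroxy-6,10-dimethyl-2-oxo-2,3,3a,4,5,8,9,11a-octahydrocyclodeca[b]furan-4-yl acetate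
Conditions: LiCl, AcOH, THF, 25 °C
Reagents that add atoms: lithium chloride, [Li+].[Cl-]
Why: Acid-assisted SN2 opening of the α,β-epoxy lactone by chloride at the unhindered primary C13; the C11–O bond is not broken, so C11 keeps its configuration (3S in the chlorohydrin only through the priority change).

Step 18
Reactants: 25 (3S,3aR,4R,6Z,8S,10E,11aR)-8-[(tert-butyldimethylsilyl)oxy]-3-(chloromethyl)-3-hydroxy-6,10-dimethyl-2-oxo-2,3,3a,4,5,8,9,11a-octahydrocyclodeca[b]furan-4-yl acetate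
Product: 26 (3S,3aR,4R,6Z,8S,10E,11aR)-3-(chloromethyl)-3,8-dihydroxy-6,10-dimethyl-2-oxo-2,3,3a,4,5,8,9,11a-octahydrocyclodeca[b]furan-4-yl acetate (target)
Conditions: HF·pyridine, THF, 0 → 25 °C
Reagents that add atoms: none
Why: Fluoride-mediated desilylation under mildly acidic conditions leaves the acetate, lactone, tertiary alcohol and primary chloride untouched (basic fluoride would re-close the epoxide).

**Compound list**
1 | 4-methyl-5,6-dihydro-2H-pyran-2-one (anhydromevalonolactone) | CC1=CC(=O)OCC1 | starting material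
2 | (2Z)-5-hydroxy-N-methoxy-N,3-dimethylpent-2-enamide | CON(C)C(=O)/C=C(/C)CCO | intermediate
3 | (2Z)-5-[(tert-butyldimethylsilyl)oxy]-N-methoxy-N,3-dimethylpent-2-enamide | CON(C)C(=O)/C=C(/C)CCO[Si](C)(C)C(C)(C)C | intermediate
4 | (2Z)-5-[(tert-butyldimethylsilyl)oxy]-3-methylpent-2-enal | O=C/C=C(/C)CCO[Si](C)(C)C(C)(C)C | intermediate
5 | methyl 3-methylbut-2-enoate | CC(C)=CC(=O)OC | starting material
6 | lithium (1E)-1-methoxy-3-methylbuta-1,3-dien-1-olate | CO/C(O[Li])=C/C(C)=C | intermediate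
7 | tert-butyl{[(1Z)-1-methoxy-3-methylbuta-1,3-dien-1-yl]oxy}dimethylsilane | CO/C(O[Si](C)(C)C(C)(C)C)=C/C(C)=C | intermediate
8 | methyl (2E,5S,6Z)-9-[(tert-butyldimethylsilyl)oxy]-5-hydroxy-3,7-dimethylnona-2,6-dienoate | CC(C)(C)[Si](C)(C)OCC/C(C)=C\[C@@H](O)C/C(C)=C/C(=O)OC | intermediate
9 | methyl (2E,5S,6Z)-5,9-bis[(tert-butyldimethylsilyl)oxy]-3,7-dimethylnona-2,6-dienoate | CC(C)(C)[Si](C)(C)OCC/C(C)=C\[C@@H](O[Si](C)(C)C(C)(C)C)C/C(C)=C/C(=O)OC | intermediate
10 | tert-butyldimethyl(prop-2-yn-1-yloxy)silane | C#CCO[Si](C)(C)C(C)(C)C | starting material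
11 | (2E,5S,6Z)-5,9-bis[(tert-butyldimethylsilyl)oxy]-N-methoxy-N,3,7-trimethylnona-2,6-dienamide | CC(C)(C)[Si](C)(C)OCC/C(C)=C\[C@@H](O[Si](C)(C)C(C)(C)C)C/C(C)=C/C(=O)N(C)OC | intermediate
12 | {3-[(tert-butyldimethylsilyl)oxy]prop-1-yn-1-yl}magnesium chloride | Cl[Mg]C#CCO[Si](C)(C)C(C)(C)C | intermediate
13 | (5E,8S,9Z)-1,8,12-tris[(tert-butyldimethylsilyl)oxy]-6,10-dimethyldodeca-5,9-dien-2-yn-4-one | CC(C)(C)[Si](C)(C)OCC/C(C)=C\[C@@H](O[Si](C)(C)C(C)(C)C)C/C(C)=C/C(=O)C#CCO[Si](C)(C)C(C)(C)C | intermediate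
14 | (4R,5E,8S,9Z)-1,8,12-tris[(tert-butyldimethylsilyl)oxy]-6,10-dimethyldodeca-5,9-dien-2-yn-4-ol | CC(C)(C)[Si](C)(C)OCC/C(C)=C\[C@@H](O[Si](C)(C)C(C)(C)C)C/C(C)=C/[C@H](C#CCO[Si](C)(C)C(C)(C)C)O | intermediate
15 | sodium alkenyl(alkoxy)bis(2-methoxyethoxy)aluminate of 14 (five-membered O6–Al–C11 ring) | CC(C)(C)[Si](C)(C)OCC/C(C)=C\[C@@H](O[Si](C)(C)C(C)(C)C)C/C(C)=C/[C@@H]1C=C(CO[Si](C)(C)C(C)(C)C)[Al-](OCCOC)(OCCOC)O1.[Na+] | intermediate
16 | (2Z,4R,5E,8S,9Z)-1,8,12-tris[(tert-butyldimethylsilyl)oxy]-2-iodo-6,10-dimethyldodeca-2,5,9-trien-4-ol | CC(C)(C)[Si](C)(C)OCC/C(C)=C\[C@@H](O[Si](C)(C)C(C)(C)C)C/C(C)=C/[C@H](/C=C(\I)CO[Si](C)(C)C(C)(C)C)O | intermediate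
17 | (5R)-5-{(1E,4S,5Z)-4,8-bis[(tert-butyldimethylsilyl)oxy]-2,6-dimethylocta-1,5-dien-1-yl}-3-{[(tert-butyldimethylsilyl)oxy]methyl}furan-2(5H)-one | CC(C)(C)[Si](C)(C)OCC/C(C)=C\[C@@H](O[Si](C)(C)C(C)(C)C)C/C(C)=C/[C@H]1OC(=O)C(CO[Si](C)(C)C(C)(C)C)=C1 | intermediate
18 | (5R)-5-{(1E,4S,5Z)-4-[(tert-butyldimethylsilyl)oxy]-8-hydroxy-2,6-dimethylocta-1,5-dien-1-yl}-3-(hydroxymethyl)furan-2(5H)-one | OCC/C(C)=C\[C@@H](O[Si](C)(C)C(C)(C)C)C/C(C)=C/[C@H]1OC(=O)C(CO)=C1 | intermediate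
19 | (5R)-3-(bromomethyl)-5-{(1E,4S,5Z)-4-[(tert-butyldimethylsilyl)oxy]-8-hydroxy-2,6-dimethylocta-1,5-dien-1-yl}furan-2(5H)-one | OCC/C(C)=C\[C@@H](O[Si](C)(C)C(C)(C)C)C/C(C)=C/[C@H]1OC(=O)C(CBr)=C1 | intermediate
20 | (3Z,5S,7E)-8-[(2R)-4-(bromomethyl)-5-oxo-2,5-dihydrofuran-2-yl]-5-[(tert-butyldimethylsilyl)oxy]-3,7-dimethylocta-3,7-dienal | O=CC/C(C)=C\[C@@H](O[Si](C)(C)C(C)(C)C)C/C(C)=C/[C@H]1OC(=O)C(CBr)=C1 | intermediate
21 | allylchromium dichloride derived from 20 (CrCl2 unit on C13, trivalent chromium) | O=CC/C(C)=C\[C@@H](O[Si](C)(C)C(C)(C)C)C/C(C)=C/[C@H]1OC(=O)C(C[Cr](Cl)Cl)=C1 | intermediate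
22 | (3aR,4S,6Z,8S,10E,11aR)-8-[(tert-butyldimethylsilyl)oxy]-4-hydroxy-6,10-dimethyl-3-methylidene-3a,4,5,8,9,11a-hexahydrocyclodeca[b]furan-2(3H)-one | O[C@H]1C/C(C)=C\[C@@H](O[Si](C)(C)C(C)(C)C)C/C(C)=C/[C@H]2OC(=O)C(=C)[C@@H]21 | intermediate
23 | (3aR,4R,6Z,8S,10E,11aR)-8-[(tert-butyldimethylsilyl)oxy]-6,10-dimethyl-3-methylidene-2-oxo-2,3,3a,4,5,8,9,11a-octahydrocyclodeca[b]furan-4-yl acetate | CC(=O)O[C@@H]1C/C(C)=C\[C@@H](O[Si](C)(C)C(C)(C)C)C/C(C)=C/[C@H]2OC(=O)C(=C)[C@@H]21 | intermediate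
24 | (3R,3aR,4R,6Z,8S,10E,11aR)-8-[(tert-butyldimethylsilyl)oxy]-6,10-dimethyl-2-oxo-3a,4,5,8,9,11a-hexahydro-2H-spiro[cyclodeca[b]furan-3,2'-oxiran]-4-yl acetate | CC(=O)O[C@@H]1C/C(C)=C\[C@@H](O[Si](C)(C)C(C)(C)C)C/C(C)=C/[C@H]2OC(=O)[C@]3(CO3)[C@@H]21 | intermediate
25 | (3S,3aR,4R,6Z,8S,10E,11aR)-8-[(tert-butyldimethylsilyl)oxy]-3-(chloromethyl)-3-hydroxy-6,10-dimethyl-2-oxo-2,3,3a,4,5,8,9,11a-octahydrocyclodeca[b]furan-4-yl acetate | CC(=O)O[C@@H]1C/C(C)=C\[C@@H](O[Si](C)(C)C(C)(C)C)C/C(C)=C/[C@H]2OC(=O)[C@](O)(CCl)[C@@H]21 | intermediate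
26 | (3S,3aR,4R,6Z,8S,10E,11aR)-3-(chloromethyl)-3,8-dihydroxy-6,10-dimethyl-2-oxo-2,3,3a,4,5,8,9,11a-octahydrocyclodeca[b]furan-4-yl acetate | CC(=O)O[C@@H]1C/C(C)=C\[C@@H](O)C/C(C)=C/[C@H]2OC(=O)[C@](O)(CCl)[C@@H]21 | target

**Step count**
Total: 18 steps. Longest linear sequence: 17 steps (1 → 26 through steps 1–3 and 5–18); step 4 is a one-step side branch.

**Three steps most likely to fail, with fallbacks**

Step 14 (Barbier macrocyclisation). Risks are oligomerisation, protonation of the allylchromium to the 3-methylbutenolide, 1,4-elimination with opening of the butenolide to a dienoic acid, and an unexpected C7/C8 outcome in the ten-membered transition state. The fallback sets out from 19 and comes back at 23. Stannylation of 19 with (Bu3Sn)2 under Pd(PPh3)4 catalysis gives the allylstannane (5R)-5-{(1E,4S,5Z)-4-[(tert-butyldimethylsilyl)oxy]-8-hydroxy-2,6-dimethylocta-1,5-dien-1-yl}-3-[(tributylstannyl)methyl]furan-2(5H)-one F4. Dess–Martin oxidation then gives the stannyl aldehyde (3Z,5S,7E)-5-[(tert-butyldimethylsilyl)oxy]-3,7-dimethyl-8-{(2R)-5-oxo-4-[(tributylstannyl)methyl]-2,5-dihydrofuran-2-yl}octa-3,7-dienal F5. BF3·OEt2 in CH2Cl2 at −78 °C under high dilution closes the ring through an open, non-chelated SE2′ transition state, the mode that makes crotyl-type stannanes syn-selective. It is therefore expected to give directly the 7,8-syn alcohol (3aR,4R,6Z,8S,10E,11aR)-8-[(tert-butyldimethylsilyl)oxy]-4-hydroxy-6,10-dimethyl-3-methylidene-3a,4,5,8,9,11a-hexahydrocyclodeca[b]furan-2(3H)-one F6, which is acetylated (Ac2O, DMAP, pyridine) to 23, so that the inversion step is bypassed.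

Step 15 (Mitsunobu inversion). Risks are E2 elimination towards a conjugated diene, no reaction at the hindered ring carbinol, or phosphine addition to the methylene lactone. The fallback sets out from 22 and comes back at 23. ClCH2SO2Cl and pyridine in CH2Cl2 at 0 °C convert 22 into the sulfonate (3aS,4S,6Z,8S,10E,11aR)-8-[(tert-butyldimethylsilyl)oxy]-6,10-dimethyl-3-methylidene-2-oxo-2,3,3a,4,5,8,9,11a-octahydrocyclodeca[b]furan-4-yl chloromethanesulfonate F7. This small, highly reactive leaving group is displaced by CsOAc with 18-crown-6 in toluene (SN2, inversion) to give 23 without any phosphine present.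

Step 5 (vinylogous aldol). Risks are low reactivity of the β,β-disubstituted enal, Z/E leakage of 4 under the Lewis acid, and insufficient or reversed facial selectivity. The fallback sets out from 4 and comes back at 9. Propargylation of 4 with allenylboronic acid pinacol ester under chiral phosphoric acid catalysis (the TRIP antipode that gives the S carbinol) gives the homopropargylic alcohol (4S,5Z)-8-[(tert-butyldimethylsilyl)oxy]-6-methyloct-5-en-1-yn-4-ol F1. Silylation (TBSCl, imidazole) gives (4S,5Z)-4,8-bis[(tert-butyldimethylsilyl)oxy]-6-methyloct-5-en-1-yne F2. Zirconium-catalysed carboalumination (Me3Al, Cp2ZrCl2 cat., CH2Cl2) adds methyl and aluminium syn across the alkyne to give the alkenylalane dimethyl{(1E,4S,5Z)-4,8-bis[(tert-butyldimethylsilyl)oxy]-2,6-dimethylocta-1,5-dien-1-yl}alane F3, which is quenched in the same flask with ClCO2Me to give 9 with the E geometry fixed by the syn addition.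

**Further compounds**
F1 | step 5 | (4S,5Z)-8-[(tert-butyldimethylsilyl)oxy]-6-methyloct-5-en-1-yn-4-ol | CC(C)(C)[Si](C)(C)OCC/C(C)=C\[C@@H](O)CC#C
F2 | step 5 | (4S,5Z)-4,8-bis[(tert-butyldimethylsilyl)oxy]-6-methyloct-5-en-1-yne | CC(C)(C)[Si](C)(C)OCC/C(C)=C\[C@@H](O[Si](C)(C)C(C)(C)C)CC#C
F3 | step 5 | dimethyl{(1E,4S,5Z)-4,8-bis[(tert-butyldimethylsilyl)oxy]-2,6-dimethylocta-1,5-dien-1-yl}alane | CC(C)(C)[Si](C)(C)OCC/C(C)=C\[C@@H](O[Si](C)(C)C(C)(C)C)C/C(C)=C/[Al](C)C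
F4 | step 14 | (5R)-5-{(1E,4S,5Z)-4-[(tert-butyldimethylsilyl)oxy]-8-hydroxy-2,6-dimethylocta-1,5-dien-1-yl}-3-[(tributylstannyl)methyl]furan-2(5H)-one | OCC/C(C)=C\[C@@H](O[Si](C)(C)C(C)(C)C)C/C(C)=C/[C@H]1OC(=O)C(C[Sn](CCCC)(CCCC)CCCC)=C1
F5 | step 14 | (3Z,5S,7E)-5-[(tert-butyldimethylsilyl)oxy]-3,7-dimethyl-8-{(2R)-5-oxo-4-[(tributylstannyl)methyl]-2,5-dihydrofuran-2-yl}octa-3,7-dienal | O=CC/C(C)=C\[C@@H](O[Si](C)(C)C(C)(C)C)C/C(C)=C/[C@H]1OC(=O)C(C[Sn](CCCC)(CCCC)CCCC)=C1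
F6 | step 14 | (3aR,4R,6Z,8S,10E,11aR)-8-[(tert-butyldimethylsilyl)oxy]-4-hydroxy-6,10-dimethyl-3-methylidene-3a,4,5,8,9,11a-hexahydrocyclodeca[b]furan-2(3H)-one | O[C@@H]1C/C(C)=C\[C@@H](O[Si](C)(C)C(C)(C)C)C/C(C)=C/[C@H]2OC(=O)C(=C)[C@@H]21
F7 | step 15 | (3aS,4S,6Z,8S,10E,11aR)-8-[(tert-butyldimethylsilyl)oxy]-6,10-dimethyl-3-methylidene-2-oxo-2,3,3a,4,5,8,9,11a-octahydrocyclodeca[b]furan-4-yl chloromethanesulfonate | ClCS(=O)(=O)O[C@H]1C/C(C)=C\[C@@H](O[Si](C)(C)C(C)(C)C)C/C(C)=C/[C@H]2OC(=O)C(=C)[C@@H]21
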